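The geranyl chain is written onto ring A by cutting two bonds at once: benzylic C1'–C2' and C3'–CH3. Cp2ZrCl2-catalysed syn-methylalumination of 6-methylhept-5-en-1-yne fixes the (E)-C2'=C3' geometry, and zerovalent nickel joins the alkenylalane to a ring A benzylic chloride in the same pot. The feature exploited is the benzylic CH2 (C1') on ring A bonded to a trisubstituted alkene whose C3' methyl sits cis to C1', the imprint of syn methyl–metal addition to a terminal alkyne. The precursor is the complete (E)-stilbene carrying CH2Cl ortho to the ring A oxygen, all three phenols being TIPS ethers that resist base and silyl migration.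

Key step: step 8

Assumption: ring A is the ring bearing the C10 chain and one oxygen, ring B is the 3,5-dioxygenated ring, and the chain carbons run from C1' (benzylic) to C8'. TIPS is triisopropylsilyl. Lithium acetylide–ethylenediamine complex (LiC≡CH·H2NCH2CH2NH2) is bought as such.

Step 1
Reactants: 1 3,5-dihydroxybenzaldehyde
Product: 2 3,5-bis(triisopropylsilyloxy)benzaldehyde
Conditions: TIPSCl, imidazole, DMF, 0 °C to rt
Reagents that add atoms: chlorotriisopropylsilane (TIPSCl), CC(C)[Si](Cl)(C(C)C)C(C)C
Why: Imidazole-promoted O-silylation of phenols should cap both ring B hydroxyls quickly and leave the aldehyde untouched.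

Step 2
Reactants: 2 3,5-bis(triisopropylsilyloxy)benzaldehyde
Product: 3 1-ethenyl-3,5-bis(triisopropylsilyloxy)benzene
Conditions: Ph3PCH3Br, n-BuLi, THF, 0 °C; then 2, 0 °C to rt
Reagents that add atoms: methyltriphenylphosphonium bromide, C[P+](c1ccccc1)(c1ccccc1)c1ccccc1.[Br-]
Why: Wittig methylenation of a non-enolisable aryl aldehyde by the non-stabilised ylide should give the styrene, and aryl TIPS ethers tolerate the lithium ylide at this temperature.

Step 3
Reactants: 4 5-bromosalicylaldehyde (5-bromo-2-hydroxybenzaldehyde)
Product: 5 5-bromo-2-(triisopropylsilyloxy)benzaldehyde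
Conditions: TIPSCl, imidazole, DMAP (cat.), DMF, rt
Reagents that add atoms: chlorotriisopropylsilane (TIPSCl), CC(C)[Si](Cl)(C(C)C)C(C)C
Why: The same imidazole-promoted O-silylation should overcome the hydrogen bond to the aldehyde, and the bulky TIPS group is chosen because this oxygen must later sit next to hot amine base and a benzylic alkoxide.

Step 4
Reactants: 5 5-bromo-2-(triisopropylsilyloxy)benzaldehyde; 3 1-ethenyl-3,5-bis(triisopropylsilyloxy)benzene
Product: 6 5-[(E)-2-[3,5-bis(triisopropylsilyloxy)phenyl]ethenyl]-2-(triisopropylsilyloxy)benzaldehyde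
Conditions: Pd(OAc)2 (cat.), P(o-tol)3, Et3N, DMF, 90 °C
Reagents that add atoms: none
Why: In this Mizoroki–Heck reaction zerovalent palladium inserts into the C–Br bond, the aryl group is delivered to the unsubstituted alkene terminus and syn β-hydride elimination should give the (E)-stilbene, while the anhydrous amine base spares the silyl ethers and the aldehyde.

Step 5
Reactants: 6 5-[(E)-2-[3,5-bis(triisopropylsilyloxy)phenyl]ethenyl]-2-(triisopropylsilyloxy)benzaldehyde
Product: 7 [5-[(E)-2-[3,5-bis(triisopropylsilyloxy)phenyl]ethenyl]-2-(triisopropylsilyloxy)phenyl]methanol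
Conditions: NaBH4, THF/MeOH, –10 to 0 °C; aq. NH4Cl quench at 0 °C
Reagents that add atoms: none
Why: Borohydride reduction should convert only the aryl aldehyde, and low temperature, short contact time and the bulk of TIPS hold back 1,4 O-to-O silyl migration in the intermediate alkoxyborate.

Step 6
Reactants: 7 [5-[(E)-2-[3,5-bis(triisopropylsilyloxy)phenyl]ethenyl]-2-(triisopropylsilyloxy)phenyl]methanol
Product: 9 [2-(chloromethyl)-4-[(E)-2-[3,5-bis(triisopropylsilyloxy)phenyl]ethenyl]phenoxy]triisopropylsilane, via benzylic methanesulfonate 8 (not isolated)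
Conditions: MsCl, Et3N, THF, 0 °C; then LiCl, 0 °C to rt
Reagents that add atoms: methanesulfonyl chloride, CS(=O)(=O)Cl (atoms of intermediate 8); lithium chloride, [Li+].[Cl-]
Why: Mesylation of the primary benzylic alcohol followed by SN2 displacement with chloride in the same flask uses neither acid nor fluoride, so the ortho silyl ether should stay in place and no ortho-quinone methide can form.

Step 7
Reactants: 10 5-bromo-2-methylpent-2-ene; 11 lithium acetylide–ethylenediamine complex (LiC≡CH·H2NCH2CH2NH2)
Product: 12 6-methylhept-5-en-1-yne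
Conditions: DMSO, 10 °C to rt; distillation
Reagents that add atoms: none
Why: SN2 alkylation of the monolithium acetylide at the unhindered primary bromide in a dipolar aprotic solvent should give the terminal enyne, with the trisubstituted alkene as a spectator.

Step 8
Reactants: 12 6-methylhept-5-en-1-yne; 13 trimethylaluminium; 9 [2-(chloromethyl)-4-[(E)-2-[3,5-bis(triisopropylsilyloxy)phenyl]ethenyl]phenoxy]triisopropylsilane
Product: 15 [4-[(E)-2-[3,5-bis(triisopropylsilyloxy)phenyl]ethenyl]-2-[(2E)-3,7-dimethylocta-2,6-dien-1-yl]phenoxy]triisopropylsilane (tris-TIPS ether of the target), via (E)-alkenyldimethylalane 14 (not isolated)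
Conditions: 12, AlMe3, Cp2ZrCl2 (25 mol %), ClCH2CH2Cl, 0 °C to rt; volatiles and excess AlMe3 removed in vacuo; then 9, NiCl2(PPh3)2/n-BuLi (5 mol %), THF, 0 °C to rt
Reagents that add atoms: none
Why: AlMe3 activated by Cp2ZrCl2 adds methyl and metal syn across the terminal alkyne of 12, methyl to the internal carbon (future C3') and aluminium to the terminal carbon (future C2'), so only the (E)-alkenyldimethylalane 14 should form. Zerovalent nickel, made from NiCl2(PPh3)2 and n-BuLi, then inserts into the benzylic C–Cl bond of 9, the alkenyl group transmetalates from aluminium to nickel, and reductive elimination forms C1'–C2' with retention of alkene geometry. The closest known reaction type is the Negishi zirconium-catalysed methylalumination of terminal alkynes followed in the same pot by nickel- or palladium-catalysed coupling of the alkenylalane with benzylic chlorides. No ring is closed and no stereocentre is created; the one stereogenic element, the (E)-C2'=C3' alkene, is set by syn addition at the catalyst and not by the substrate. The step needs regioselective methyl delivery (secured by the terminal alkyne), selectivity for the alkyne over the trisubstituted alkene of 12 and the stilbene of 9 (the alkyne is consumed before 9 is added, and both alkenes are inert to AlMe3/Cp2ZrCl2), and alkenyl instead of methyl transfer to nickel (alkenyl migrates faster from aluminium, and excess AlMe3 is stripped first). Because C1' is already fixed on ring A and the nucleophile is alkenyl and not allyl, no allylic transposition and no C- versus O-alkylation issue can arise.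

Step 9
Reactants: 15 [4-[(E)-2-[3,5-bis(triisopropylsilyloxy)phenyl]ethenyl]-2-[(2E)-3,7-dimethylocta-2,6-dien-1-yl]phenoxy]triisopropylsilane
Product: 16 5-[(E)-2-[3-[(2E)-3,7-dimethylocta-2,6-dien-1-yl]-4-hydroxyphenyl]ethenyl]benzene-1,3-diol (target)
Conditions: TBAF, AcOH, THF, 0 °C to rt
Reagents that add atoms: none
Why: Fluoride-mediated desilylation, driven by the strong Si–F bond, should free all three phenols, and the acetic acid buffer keeps the electron-rich stilbene phenols protonated while being far too weak to cyclise the ortho-geranyl phenol to a chroman.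

Compound list
1 | 3,5-dihydroxybenzaldehyde | O=Cc1cc(O)cc(O)c1 | starting material
2 | 3,5-bis(triisopropylsilyloxy)benzaldehyde | O=Cc1cc(O[Si](C(C)C)(C(C)C)C(C)C)cc(O[Si](C(C)C)(C(C)C)C(C)C)c1 | intermediate
3 | 1-ethenyl-3,5-bis(triisopropylsilyloxy)benzene | C=Cc1cc(O[Si](C(C)C)(C(C)C)C(C)C)cc(O[Si](C(C)C)(C(C)C)C(C)C)c1 | intermediate
4 | 5-bromosalicylaldehyde (5-bromo-2-hydroxybenzaldehyde) | O=Cc1cc(Br)ccc1O | starting material
5 | 5-bromo-2-(triisopropylsilyloxy)benzaldehyde | O=Cc1cc(Br)ccc1O[Si](C(C)C)(C(C)C)C(C)C | intermediate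
6 | 5-[(E)-2-[3,5-bis(triisopropylsilyloxy)phenyl]ethenyl]-2-(triisopropylsilyloxy)benzaldehyde | O=Cc1cc(/C=C/c2cc(O[Si](C(C)C)(C(C)C)C(C)C)cc(O[Si](C(C)C)(C(C)C)C(C)C)c2)ccc1O[Si](C(C)C)(C(C)C)C(C)C | intermediate
7 | [5-[(E)-2-[3,5-bis(triisopropylsilyloxy)phenyl]ethenyl]-2-(triisopropylsilyloxy)phenyl]methanol | OCc1cc(/C=C/c2cc(O[Si](C(C)C)(C(C)C)C(C)C)cc(O[Si](C(C)C)(C(C)C)C(C)C)c2)ccc1O[Si](C(C)C)(C(C)C)C(C)C | intermediate
8 | [5-[(E)-2-[3,5-bis(triisopropylsilyloxy)phenyl]ethenyl]-2-(triisopropylsilyloxy)phenyl]methyl methanesulfonate | CS(=O)(=O)OCc1cc(/C=C/c2cc(O[Si](C(C)C)(C(C)C)C(C)C)cc(O[Si](C(C)C)(C(C)C)C(C)C)c2)ccc1O[Si](C(C)C)(C(C)C)C(C)C | intermediate (not isolated)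
9 | [2-(chloromethyl)-4-[(E)-2-[3,5-bis(triisopropylsilyloxy)phenyl]ethenyl]phenoxy]triisopropylsilane | ClCc1cc(/C=C/c2cc(O[Si](C(C)C)(C(C)C)C(C)C)cc(O[Si](C(C)C)(C(C)C)C(C)C)c2)ccc1O[Si](C(C)C)(C(C)C)C(C)C | intermediate
10 | 5-bromo-2-methylpent-2-ene | CC(C)=CCCBr | starting material
11 | lithium acetylide–ethylenediamine complex | [Li+].[C-]#C.NCCN | starting material
12 | 6-methylhept-5-en-1-yne | C#CCCC=C(C)C | intermediate
13 | trimethylaluminium | C[Al](C)C | starting material
14 | [(1E)-2,6-dimethylhepta-1,5-dien-1-yl]dimethylalane | C[Al](C)/C=C(\C)CCC=C(C)C | intermediate (not isolated)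
15 | [4-[(E)-2-[3,5-bis(triisopropylsilyloxy)phenyl]ethenyl]-2-[(2E)-3,7-dimethylocta-2,6-dien-1-yl]phenoxy]triisopropylsilane | CC(C)=CCC/C(C)=C/Cc1cc(/C=C/c2cc(O[Si](C(C)C)(C(C)C)C(C)C)cc(O[Si](C(C)C)(C(C)C)C(C)C)c2)ccc1O[Si](C(C)C)(C(C)C)C(C)C | intermediate
16 | 5-[(E)-2-[3-[(2E)-3,7-dimethylocta-2,6-dien-1-yl]-4-hydroxyphenyl]ethenyl]benzene-1,3-diol | CC(C)=CCC/C(C)=C/Cc1cc(/C=C/c2cc(O)cc(O)c2)ccc1O | target

Total step count: 9 steps.
Longest linear sequence: 7 steps (steps 1, 2, 4, 5, 6, 8, 9, from 3,5-dihydroxybenzaldehyde to the target).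

Steps most likely to fail

Step 8. The methylalumination may stop short or lose regiocontrol. Residual AlMe3 may hand a methyl group to the benzylic position or, as a Lewis acid, ionise the electron-rich benzylic chloride so that it alkylates another arene. Nickel may also couple two benzylic units reductively. The fallback keeps the same two bonds but separates the events and reverses the polarity of the coupling. It sets out from 12 and 9 and comes back at 15. Alkenylalane 14, made from 12 and 13 as above, is quenched with I2 in THF at –30 to 0 °C to give (E)-1-iodo-2,6-dimethylhepta-1,5-diene F1, which can be purified and checked for geometry. Chloride 9 is treated with Zn dust and LiCl in THF at rt to give [5-[(E)-2-[3,5-bis(triisopropylsilyloxy)phenyl]ethenyl]-2-(triisopropylsilyloxy)benzyl]zinc chloride F2. A Negishi coupling of F2 with F1 under Pd(PPh3)4 in THF at rt to 50 °C should then give 15 with retention of the alkene geometry, in the absence of any aluminium Lewis acid.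

Step 4. The silyl ether ortho to the aldehyde may be lost under hot amine hydrobromide. Arylation may also occur at the internal alkene carbon to give a 1,1-diarylethene, and the catalyst may precipitate before the electron-rich bromide is consumed. The fallback replaces the Heck reaction by a Suzuki–Miyaura coupling. It sets out from 3 and 5 and comes back at 6. Cross-metathesis of 3 with vinylboronic acid pinacol ester (second-generation Grubbs catalyst, CH2Cl2, 40 °C) should give 2-[(E)-2-[3,5-bis(triisopropylsilyloxy)phenyl]ethenyl]-4,4,5,5-tetramethyl-1,3,2-dioxaborolane F3. Coupling of F3 with bromide 5 (Pd(dppf)Cl2, K3PO4, dioxane/H2O, 60 °C) transfers the preformed (E)-alkenyl group with retention and gives 6, so the regiochemistry question of the insertion step disappears.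

Step 7. The basic acetylide may eliminate HBr from the homoallylic bromide instead of substituting it. The amine may also move the triple bond, and the volatile enyne may be lost during isolation. The fallback turns the bromide into the nucleophile, so that elimination is impossible, and builds the alkyne by one-carbon homologation. It sets out from 10 and comes back at 12. Bromide 10 and Mg in THF give (4-methylpent-3-en-1-yl)magnesium bromide F4. Formylation with DMF at 0 °C and aqueous HCl work-up gives 5-methylhex-4-enal F5. Ohira–Bestmann homologation (dimethyl (1-diazo-2-oxopropyl)phosphonate, K2CO3, MeOH, rt) converts F5 into 12.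

Further compounds
F1 | step 8 | (E)-1-iodo-2,6-dimethylhepta-1,5-diene | I/C=C(\C)CCC=C(C)C
F2 | step 8 | [5-[(E)-2-[3,5-bis(triisopropylsilyloxy)phenyl]ethenyl]-2-(triisopropylsilyloxy)benzyl]zinc chloride | Cl[Zn]Cc1cc(/C=C/c2cc(O[Si](C(C)C)(C(C)C)C(C)C)cc(O[Si](C(C)C)(C(C)C)C(C)C)c2)ccc1O[Si](C(C)C)(C(C)C)C(C)C
F3 | step 4 | 2-[(E)-2-[3,5-bis(triisopropylsilyloxy)phenyl]ethenyl]-4,4,5,5-tetramethyl-1,3,2-dioxaborolane | CC1(C)OB(/C=C/c2cc(O[Si](C(C)C)(C(C)C)C(C)C)cc(O[Si](C(C)C)(C(C)C)C(C)C)c2)OC1(C)C
F4 | step 7 | (4-methylpent-3-en-1-yl)magnesium bromide | CC(C)=CCC[Mg]Br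
F5 | step 7 | 5-methylhex-4-enal | CC(C)=CCCC=O
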